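**Strategy**

Ring B is cut at C7–C8 and C9–C12. Its C7=C8 ring alkene together with the exocyclic C9=C12 bromomethylidene is a 3-methylenecyclohexene unit, the pattern left when a 1,6-enyne cyclises 6-endo and the outer alkene carbon migrates onto the inner alkyne carbon. One gold-catalysed isomerisation therefore closes ring B, forms C7–C8 and moves C12 (with its bromine) from C7 to C9. The precursor is the fully functionalised ring A cyclohexane (C1 silyl ether, C3 bromide) whose quaternary C6 carries a (Z)-2-bromovinyl group and a but-3-ynyl chain; its three stereocentres come from a CBS reduction, a conformationally controlled Michael alkylation, a hydroxyl-directed epoxidation and an invertive bromination.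

Key step: step 13

Remark: atom labels C1–C12 in the text are those of the target (C1 carbinol carbon, C3 CHBr, C5 CMe2, C6 spiro carbon, ring B C7–C11, C12 the bromomethylidene carbon), while locants inside systematic names follow nomenclature; the bromovinyl group of the precursor is made (Z), since a shift of C12 with retention should carry a bromine that is cis to C6 to the C10 side of C9=C12 (the (E) geometry required), whereas an (E)-bromovinyl group should end as the (Z)-diene.

**Route**

Step 1
Reactants: 1 ethyl 2,6,6-trimethyl-4-oxocyclohex-2-ene-1-carboxylate (racemic)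
Product: 2 ethyl (4S)-4-hydroxy-2,6,6-trimethylcyclohex-2-ene-1-carboxylate (both epimers at the ester-bearing carbon)
Conditions: (R)-2-methyl-CBS-oxazaborolidine [(R)-1-methyl-3,3-diphenyltetrahydro-1H,3H-pyrrolo[1,2-c][1,3,2]oxazaborole] (10 mol%), BH3·SMe2, THF, −20 °C; then MeOH
Reagents that add atoms: none
Why: Corey–Bakshi–Shibata reduction, in which the enone alkene side acts as the large group, so the (R)-catalyst should deliver hydride to give the (S)-carbinol at C3 in both enantiomers of 1 (reagent control), and the ester-bearing carbon, still a mixture, is planarised in step 3.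

Step 2
Reactants: 2 ethyl (4S)-4-hydroxy-2,6,6-trimethylcyclohex-2-ene-1-carboxylate
Product: 3 ethyl (4S)-4-[(tert-butyldimethylsilyl)oxy]-2,6,6-trimethylcyclohex-2-ene-1-carboxylate
Conditions: TBSCl, imidazole, DMF, rt
Reagents that add atoms: tert-butyldimethylsilyl chloride, CC(C)(C)[Si](C)(C)Cl
Why: Imidazole-promoted silylation of a secondary alcohol, which masks the hydroxyl for the base, hydride and oxidation steps and provides the bulky group that fixes the ring conformation in step 3.

Step 3
Reactants: 3 ethyl (4S)-4-[(tert-butyldimethylsilyl)oxy]-2,6,6-trimethylcyclohex-2-ene-1-carboxylate; 4 methyl acrylate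
Product: 6 ethyl (1S,4S)-4-[(tert-butyldimethylsilyl)oxy]-1-(3-methoxy-3-oxopropyl)-2,6,6-trimethylcyclohex-2-ene-1-carboxylate, via lithium dienolate 5 (not isolated)
Conditions: LiN(iPr)2, THF, −78 °C; then 4, −78 °C; AcOH
Reagents that add atoms: methyl acrylate (4), C=CC(=O)OC
Why: Michael addition of an ester dienolate through its α-carbon C6, in which both epimers of 3 give the same planar dienolate 5, the silyloxy group sits pseudoequatorial so that the pseudoaxial C5 methyl blocks the opposite face, and the acrylate should therefore add cis to the silyloxy group and set C6 as (S).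

Step 4
Reactants: 6 ethyl (1S,4S)-4-[(tert-butyldimethylsilyl)oxy]-1-(3-methoxy-3-oxopropyl)-2,6,6-trimethylcyclohex-2-ene-1-carboxylate; 7 dimethyl (1-diazo-2-oxopropyl)phosphonate
Product: 9 ethyl (1S,4S)-1-(but-3-yn-1-yl)-4-[(tert-butyldimethylsilyl)oxy]-2,6,6-trimethylcyclohex-2-ene-1-carboxylate, via aldehyde 8 (not isolated)
Conditions: iBu2AlH (1.1 equiv), CH2Cl2, −78 °C; then MeOH, K2CO3, 7, −78 °C → rt
Reagents that add atoms: dimethyl (1-diazo-2-oxopropyl)phosphonate (7), CC(=O)C(=[N+]=[N-])P(=O)(OC)OC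
Why: One-pot partial ester reduction and Seyferth–Gilbert homologation with the Ohira–Bestmann reagent, in which the hydride at −78 °C attacks only the unhindered methyl ester (the ethyl ester on quaternary C6 is shielded) and the aldehyde 8 released by methanol is turned into the terminal alkyne C9≡C8.

Step 5
Reactants: 9 ethyl (1S,4S)-1-(but-3-yn-1-yl)-4-[(tert-butyldimethylsilyl)oxy]-2,6,6-trimethylcyclohex-2-ene-1-carboxylate
Product: 10 [(1S,4S)-1-(but-3-yn-1-yl)-4-[(tert-butyldimethylsilyl)oxy]-2,6,6-trimethylcyclohex-2-en-1-yl]methanol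
Conditions: LiAlH4, THF, 0 °C → rt
Reagents that add atoms: none
Why: LiAlH4 reduction of the hindered ester to the neopentyl primary alcohol, with the silyl ether, the isolated alkene and the unactivated terminal alkyne inert.

Step 6
Reactants: 10 [(1S,4S)-1-(but-3-yn-1-yl)-4-[(tert-butyldimethylsilyl)oxy]-2,6,6-trimethylcyclohex-2-en-1-yl]methanol
Product: 11 (1S,4S)-1-(but-3-yn-1-yl)-4-[(tert-butyldimethylsilyl)oxy]-2,6,6-trimethylcyclohex-2-ene-1-carbaldehyde
Conditions: Dess–Martin periodinane, CH2Cl2, 0 °C → rt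
Reagents that add atoms: none
Why: Dess–Martin oxidation of a primary alcohol under neutral conditions to the C7 aldehyde, which has no α-hydrogen and so can neither enolise nor epimerise.

Step 7
Reactants: 11 (1S,4S)-1-(but-3-yn-1-yl)-4-[(tert-butyldimethylsilyl)oxy]-2,6,6-trimethylcyclohex-2-ene-1-carbaldehyde; 12 (bromomethyl)triphenylphosphonium bromide
Product: 13 {[(1S,4S)-4-[(Z)-2-bromoethenyl]-4-(but-3-yn-1-yl)-3,5,5-trimethylcyclohex-2-en-1-yl]oxy}(tert-butyl)dimethylsilane
Conditions: 12, KOtBu (less than 12), THF, −78 °C; then 11, −78 → 0 °C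
Reagents that add atoms: (bromomethyl)triphenylphosphonium bromide (12), [Br-].BrC[P+](c1ccccc1)(c1ccccc1)c1ccccc1
Why: Wittig bromomethylenation with the non-stabilised ylide Ph3P=CHBr, which at low temperature should favour the (Z)-bromoalkene through the kinetic cis-oxaphosphetane, the minor (E) isomer being removed by chromatography and the base kept below the amount of 12 so that the alkyne is not deprotonated.

Step 8
Reactants: 13 {[(1S,4S)-4-[(Z)-2-bromoethenyl]-4-(but-3-yn-1-yl)-3,5,5-trimethylcyclohex-2-en-1-yl]oxy}(tert-butyl)dimethylsilane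
Product: 14 (1S,4S)-4-[(Z)-2-bromoethenyl]-4-(but-3-yn-1-yl)-3,5,5-trimethylcyclohex-2-en-1-ol
Conditions: HF·pyridine, pyridine, THF, 0 °C → rt
Reagents that add atoms: none
Why: Fluoride cleavage of the secondary silyl ether under buffered acidic conditions, chosen because basic fluoride could dehydrobrominate the (Z)-bromoalkene.

Step 9
Reactants: 14 (1S,4S)-4-[(Z)-2-bromoethenyl]-4-(but-3-yn-1-yl)-3,5,5-trimethylcyclohex-2-en-1-ol
Product: 15 (1S,2S,5S,6R)-5-[(Z)-2-bromoethenyl]-5-(but-3-yn-1-yl)-4,4,6-trimethyl-7-oxabicyclo[4.1.0]heptan-2-ol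
Conditions: VO(acac)2 (5 mol%), tBuOOH, CH2Cl2, 0 °C → rt
Reagents that add atoms: tert-butyl hydroperoxide, CC(C)(C)OO
Why: Vanadium-catalysed hydroxyl-directed epoxidation of an allylic alcohol, in which the alkoxide-bound peroxide delivers oxygen to the C1=C2 face syn to the C3 hydroxyl and so sets C1 (C–O cis to the C3 oxygen and to the butynyl chain), while the electron-poor bromoalkene and the alkyne do not react.

Step 10
Reactants: 15 (1S,2S,5S,6R)-5-[(Z)-2-bromoethenyl]-5-(but-3-yn-1-yl)-4,4,6-trimethyl-7-oxabicyclo[4.1.0]heptan-2-ol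
Product: 16 (1S,3S,6S)-6-[(Z)-2-bromoethenyl]-6-(but-3-yn-1-yl)-1,5,5-trimethylcyclohexane-1,3-diol
Conditions: LiEt3BH, THF, 0 °C → rt; then H2O
Reagents that add atoms: none
Why: SN2 opening of a trisubstituted epoxide by a nucleophilic hydride at the less substituted carbon C2, anti to the oxygen, which leaves the tertiary C1 alcohol with its configuration intact and does not touch the vinyl bromide or the alkyne.

Step 11
Reactants: 16 (1S,3S,6S)-6-[(Z)-2-bromoethenyl]-6-(but-3-yn-1-yl)-1,5,5-trimethylcyclohexane-1,3-diol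
Product: 17 (1S,3R,6S)-3-bromo-6-[(Z)-2-bromoethenyl]-6-(but-3-yn-1-yl)-1,5,5-trimethylcyclohexan-1-ol
Conditions: CBr4, PPh3, 2,6-lutidine, CH2Cl2, 0 °C → rt
Reagents that add atoms: carbon tetrabromide, BrC(Br)(Br)Br
Why: Appel bromination, in which the secondary alcohol becomes an alkoxyphosphonium ion that bromide displaces by SN2 with inversion to give the (3R)-bromide trans to the C1 oxygen, while the hindered tertiary hydroxyl is not substituted and, lying on the same face, cannot displace the leaving group.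

Step 12
Reactants: 17 (1S,3R,6S)-3-bromo-6-[(Z)-2-bromoethenyl]-6-(but-3-yn-1-yl)-1,5,5-trimethylcyclohexan-1-ol
Product: 18 {[(1S,3R,6S)-3-bromo-6-[(Z)-2-bromoethenyl]-6-(but-3-yn-1-yl)-1,5,5-trimethylcyclohexyl]oxy}triethylsilane
Conditions: Et3SiOTf, 2,6-lutidine, CH2Cl2, −78 → 0 °C
Reagents that add atoms: triethylsilyl trifluoromethanesulfonate, CC[Si](CC)(CC)OS(=O)(=O)C(F)(F)F
Why: Silylation of a hindered tertiary alcohol with a silyl triflate and a non-nucleophilic base, which prevents addition of the hydroxyl to the gold-activated alkyne in step 13.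

Step 13
Reactants: 18 {[(1S,3R,6S)-3-bromo-6-[(Z)-2-bromoethenyl]-6-(but-3-yn-1-yl)-1,5,5-trimethylcyclohexyl]oxy}triethylsilane
Product: 19 {[(1S,3R,6S,9E)-3-bromo-9-(bromomethylidene)-1,5,5-trimethylspiro[5.5]undec-7-en-1-yl]oxy}triethylsilane
Conditions: Ph3PAuNTf2 (5 mol%), CH2Cl2, 0 °C → rt
Reagents that add atoms: none
Why: Proposed new method: Ph3PAuNTf2 supplies a cationic monovalent gold centre that π-activates the terminal alkyne; the bromine-polarised alkene attacks anti to gold through C7 at the terminal carbon C8 (6-endo-dig closure of ring B, new bond C7–C8) and gives a bicyclo[4.1.0] cyclopropyl gold carbene with the carbene at C9. C12 then shifts from C8 to C9, the C7–C12 bond breaks and gold leaves, which creates C7=C8 and C9=C12, so that 18 and 19 are isomers. The closest known reaction type is the gold- or platinum-catalysed endo-type single-cleavage rearrangement of 1,6-enynes to 3-methylenecyclohexenes, which has not been shown for a 2-bromovinyl group on a quaternary ring carbon. No stereocentre is formed and C1, C3 and C6 are not touched; the only stereo-element made is the C9=C12 geometry, fixed by a suprafacial shift with retention at C12 that carries the bromine, cis to C6 in 18 and so endo on the cyclopropane, to the C10 side, which is (E). The step needs 6-endo instead of 5-exo attack, favoured because the neopentyl-type C7 reaches the unsubstituted C8 more easily than C9 and because bromine stabilises the positive charge that builds at C12 in the carbene and during the shift. The silyl ether keeps the tertiary oxygen from adding to the activated alkyne and the saturated ring A offers no second alkene.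

Step 14
Reactants: 19 {[(1S,3R,6S,9E)-3-bromo-9-(bromomethylidene)-1,5,5-trimethylspiro[5.5]undec-7-en-1-yl]oxy}triethylsilane
Product: 20 (1S,3R,6S,9E)-3-bromo-9-(bromomethylidene)-1,5,5-trimethylspiro[5.5]undec-7-en-1-ol
Conditions: HF·pyridine, pyridine, THF, 0 °C → rt
Reagents that add atoms: none
Why: Fluoride cleavage of the triethylsilyl ether, driven by the strong Si–F bond, under buffered conditions that avoid base-induced elimination of the secondary bromide and leave the bromodiene untouched.

**Compound list**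

1 | ethyl 2,6,6-trimethyl-4-oxocyclohex-2-ene-1-carboxylate (racemic) | CCOC(=O)C1C(C)=CC(=O)CC1(C)C | starting material
2 | ethyl (4S)-4-hydroxy-2,6,6-trimethylcyclohex-2-ene-1-carboxylate (both epimers at the ester-bearing carbon) | CC1(C)C[C@H](O)C=C(C)C1C(=O)OCC | intermediate
3 | ethyl (4S)-4-[(tert-butyldimethylsilyl)oxy]-2,6,6-trimethylcyclohex-2-ene-1-carboxylate (both epimers at the ester-bearing carbon) | CC1(C)C[C@H](O[Si](C)(C)C(C)(C)C)C=C(C)C1C(=O)OCC | intermediate
4 | methyl acrylate | C=CC(=O)OC | starting material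
5 | lithium dienolate of 3, lithium [(4S)-4-[(tert-butyldimethylsilyl)oxy]-2,6,6-trimethylcyclohex-2-en-1-ylidene](ethoxy)methanolate | CC1(C)C[C@H](O[Si](C)(C)C(C)(C)C)C=C(C)C1=C(OCC)O[Li] | intermediate
6 | ethyl (1S,4S)-4-[(tert-butyldimethylsilyl)oxy]-1-(3-methoxy-3-oxopropyl)-2,6,6-trimethylcyclohex-2-ene-1-carboxylate | CC1(C)C[C@H](O[Si](C)(C)C(C)(C)C)C=C(C)[C@@]1(CCC(=O)OC)C(=O)OCC | intermediate
7 | dimethyl (1-diazo-2-oxopropyl)phosphonate | CC(=O)C(=[N+]=[N-])P(=O)(OC)OC | starting material
8 | ethyl (1S,4S)-4-[(tert-butyldimethylsilyl)oxy]-2,6,6-trimethyl-1-(3-oxopropyl)cyclohex-2-ene-1-carboxylate | CC1(C)C[C@H](O[Si](C)(C)C(C)(C)C)C=C(C)[C@@]1(CCC=O)C(=O)OCC | intermediate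
9 | ethyl (1S,4S)-1-(but-3-yn-1-yl)-4-[(tert-butyldimethylsilyl)oxy]-2,6,6-trimethylcyclohex-2-ene-1-carboxylate | CC1(C)C[C@H](O[Si](C)(C)C(C)(C)C)C=C(C)[C@@]1(CCC#C)C(=O)OCC | intermediate
10 | [(1S,4S)-1-(but-3-yn-1-yl)-4-[(tert-butyldimethylsilyl)oxy]-2,6,6-trimethylcyclohex-2-en-1-yl]methanol | CC1(C)C[C@H](O[Si](C)(C)C(C)(C)C)C=C(C)[C@@]1(CCC#C)CO | intermediate
11 | (1S,4S)-1-(but-3-yn-1-yl)-4-[(tert-butyldimethylsilyl)oxy]-2,6,6-trimethylcyclohex-2-ene-1-carbaldehyde | CC1(C)C[C@H](O[Si](C)(C)C(C)(C)C)C=C(C)[C@@]1(CCC#C)C=O | intermediate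
12 | (bromomethyl)triphenylphosphonium bromide | [Br-].BrC[P+](c1ccccc1)(c1ccccc1)c1ccccc1 | starting material
13 | {[(1S,4S)-4-[(Z)-2-bromoethenyl]-4-(but-3-yn-1-yl)-3,5,5-trimethylcyclohex-2-en-1-yl]oxy}(tert-butyl)dimethylsilane | CC1(C)C[C@H](O[Si](C)(C)C(C)(C)C)C=C(C)[C@@]1(CCC#C)/C=C\Br | intermediate
14 | (1S,4S)-4-[(Z)-2-bromoethenyl]-4-(but-3-yn-1-yl)-3,5,5-trimethylcyclohex-2-en-1-ol | CC1(C)C[C@H](O)C=C(C)[C@@]1(CCC#C)/C=C\Br | intermediate
15 | (1S,2S,5S,6R)-5-[(Z)-2-bromoethenyl]-5-(but-3-yn-1-yl)-4,4,6-trimethyl-7-oxabicyclo[4.1.0]heptan-2-ol | CC1(C)C[C@H](O)[C@@H]2O[C@]2(C)[C@@]1(CCC#C)/C=C\Br | intermediate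
16 | (1S,3S,6S)-6-[(Z)-2-bromoethenyl]-6-(but-3-yn-1-yl)-1,5,5-trimethylcyclohexane-1,3-diol | CC1(C)C[C@H](O)C[C@](C)(O)[C@@]1(CCC#C)/C=C\Br | intermediate
17 | (1S,3R,6S)-3-bromo-6-[(Z)-2-bromoethenyl]-6-(but-3-yn-1-yl)-1,5,5-trimethylcyclohexan-1-ol | CC1(C)C[C@@H](Br)C[C@](C)(O)[C@@]1(CCC#C)/C=C\Br | intermediate
18 | {[(1S,3R,6S)-3-bromo-6-[(Z)-2-bromoethenyl]-6-(but-3-yn-1-yl)-1,5,5-trimethylcyclohexyl]oxy}triethylsilane | CC1(C)C[C@@H](Br)C[C@](C)(O[Si](CC)(CC)CC)[C@@]1(CCC#C)/C=C\Br | intermediate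
19 | {[(1S,3R,6S,9E)-3-bromo-9-(bromomethylidene)-1,5,5-trimethylspiro[5.5]undec-7-en-1-yl]oxy}triethylsilane | CC1(C)C[C@@H](Br)C[C@](C)(O[Si](CC)(CC)CC)[C@@]12C=C/C(=C/Br)CC2 | intermediate
20 | (1S,3R,6S,9E)-3-bromo-9-(bromomethylidene)-1,5,5-trimethylspiro[5.5]undec-7-en-1-ol | CC1(C)C[C@@H](Br)C[C@](C)(O)[C@@]12C=C/C(=C/Br)CC2 | target

**Step count and risks**

Total step count: 14. Longest linear sequence: 14 steps (1 to 20, fully linear).

Steps most likely to fail:

1. Step 13 (proposed new method). What may go wrong: closure through the inner alkyne carbon (5-exo) to a spiro[4.5] vinylcyclopentene, or loss of the bromoalkene geometry if the rearrangement leaks through an open α-bromo cation. The fallback uses known chemistry only. It sets out from aldehyde 8, isolated by working up step 4 after the hydride stage, and comes back to the route at target 20. Addition of MeMgBr (THF, −78 °C) to the aldehyde gives the secondary alcohol F1. LiAlH4 reduces the hindered ester to the diol F2. Dess–Martin oxidation of both hydroxyls gives the keto aldehyde F3. Intramolecular aldol condensation (KOH, MeOH) of the methyl ketone onto the non-enolisable C7 aldehyde forms C7=C8 and closes ring B as the spiro dienone F4. Wittig bromomethylenation with the ylide from 12 gives the bromodiene, from which the (E) isomer F5 is separated. HF·pyridine frees the allylic alcohol F6, VO(acac)2/tBuOOH gives the syn epoxy alcohol F7, LiEt3BH gives the diol F8, and CBr4/PPh3 then brominates C3 with inversion to give 20.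

2. Step 3. What may go wrong: slow addition of the congested dienolate, so that oligomerisation of the acrylate or attack through the γ-carbon takes over. The fallback sets out from 3 and comes back at aldehyde 8. The dienolate is alkylated on the same face with allyl bromide (LiN(iPr)2, THF/DMPU, −78 °C) to give the allyl ester F9. Hydroboration of the terminal alkene only (9-borabicyclo[3.3.1]nonane, then NaOH/H2O2) gives the primary alcohol F10. Dess–Martin oxidation gives 8, which enters the second stage of step 4 (K2CO3, MeOH, 7).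

3. Step 11. What may go wrong: E2 loss of the activated oxygen to a cyclohexene, or capture of the oxyphosphonium ion by the neighbouring tertiary hydroxyl. The fallback sets out from 16 and comes back at 17. The secondary hydroxyl alone is converted at −78 °C (Tf2O, pyridine, CH2Cl2) into the secondary triflate F11. Bu4NBr then displaces it with inversion at −40 → 0 °C, where elimination is slow and no phosphorus electrophile is present.

Further compounds
F1 | step 13 | ethyl (1S,4S)-4-[(tert-butyldimethylsilyl)oxy]-1-(3-hydroxybutyl)-2,6,6-trimethylcyclohex-2-ene-1-carboxylate (both carbinol epimers) | CC1(C)C[C@H](O[Si](C)(C)C(C)(C)C)C=C(C)[C@@]1(CCC(C)O)C(=O)OCC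
F2 | step 13 | 4-[(1S,4S)-4-[(tert-butyldimethylsilyl)oxy]-1-(hydroxymethyl)-2,6,6-trimethylcyclohex-2-en-1-yl]butan-2-ol (both carbinol epimers) | CC1(C)C[C@H](O[Si](C)(C)C(C)(C)C)C=C(C)[C@@]1(CCC(C)O)CO
F3 | step 13 | (1S,4S)-4-[(tert-butyldimethylsilyl)oxy]-2,6,6-trimethyl-1-(3-oxobutyl)cyclohex-2-ene-1-carbaldehyde | CC1(C)C[C@H](O[Si](C)(C)C(C)(C)C)C=C(C)[C@@]1(CCC(C)=O)C=O
F4 | step 13 | (6S,9S)-9-[(tert-butyldimethylsilyl)oxy]-7,11,11-trimethylspiro[5.5]undeca-1,7-dien-3-one | CC1(C)C[C@H](O[Si](C)(C)C(C)(C)C)C=C(C)[C@@]12C=CC(=O)CC2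
F5 | step 13 | tert-butyl{[(3S,6S,9E)-9-(bromomethylidene)-1,5,5-trimethylspiro[5.5]undeca-1,7-dien-3-yl]oxy}dimethylsilane | CC1(C)C[C@H](O[Si](C)(C)C(C)(C)C)C=C(C)[C@@]12C=C/C(=C/Br)CC2
F6 | step 13 | (3S,6S,9E)-9-(bromomethylidene)-1,5,5-trimethylspiro[5.5]undeca-1,7-dien-3-ol | CC1(C)C[C@H](O)C=C(C)[C@@]12C=C/C(=C/Br)CC2
F7 | step 13 | (1R,2S,3S,6S,9E)-9-(bromomethylidene)-1,2-epoxy-1,5,5-trimethylspiro[5.5]undec-7-en-3-ol | CC1(C)C[C@H](O)[C@@H]3O[C@]3(C)[C@@]12C=C/C(=C/Br)CC2
F8 | step 13 | (1S,3S,6S,9E)-9-(bromomethylidene)-1,5,5-trimethylspiro[5.5]undec-7-ene-1,3-diol | CC1(C)C[C@H](O)C[C@](C)(O)[C@@]12C=C/C(=C/Br)CC2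
F9 | step 3 | ethyl (1S,4S)-4-[(tert-butyldimethylsilyl)oxy]-2,6,6-trimethyl-1-(prop-2-en-1-yl)cyclohex-2-ene-1-carboxylate | CC1(C)C[C@H](O[Si](C)(C)C(C)(C)C)C=C(C)[C@@]1(CC=C)C(=O)OCC
F10 | step 3 | ethyl (1S,4S)-4-[(tert-butyldimethylsilyl)oxy]-1-(3-hydroxypropyl)-2,6,6-trimethylcyclohex-2-ene-1-carboxylate | CC1(C)C[C@H](O[Si](C)(C)C(C)(C)C)C=C(C)[C@@]1(CCCO)C(=O)OCC
F11 | step 11 | (1S,3S,4S)-4-[(Z)-2-bromoethenyl]-4-(but-3-yn-1-yl)-3-hydroxy-3,5,5-trimethylcyclohexyl trifluoromethanesulfonate | CC1(C)C[C@H](OS(=O)(=O)C(F)(F)F)C[C@](C)(O)[C@@]1(CCC#C)/C=C\Br
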